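## Structural features

Pervilleanone is an isoflavanone: a chroman-4-one in which benzo ring A (7-OH) is fused to the dihydropyranone ring C (O1, C2H2, C3, C4=O), and C3 carries aryl ring B. Ring B is pentasubstituted with five different neighbours in a row: C1' (bond to C3), C2'–OH, C3'–OMe, C4'–OMe and C5'–C(CH3)2CH=CH2; only C6' keeps a hydrogen. The single stereocentre, C3 (R), has no stereogenic neighbour. It is a tertiary carbon that is both benzylic and α to the C4 ketone, so it enolises easily, and base can also open ring C by β-elimination of the O1 phenoxide. The other fragile groups are the monosubstituted vinyl group (no hydrogenolysis, no free bromine), the two phenols, and the 2'-OH/C4=O pair, which can cyclodehydrate under strong acid. The real difficulties are the contiguous ring B pattern, with a quaternary allylic carbon next to an oxygenated carbon, and obtaining C3 as one enantiomer and keeping it through the last steps. The key step exploits the C3'(OMe)–C4'(O)–C5'(C) triad of ring B: a C4'–C5' aryne polarised by the C3' methoxy group takes the carbon substituent at C5' and leaves a metal at C4' that becomes the oxygen.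

## Logic of the disconnections

19 ⇒ 18. The two O–CH2 acetal bonds on O7 and O2' are added in the retrosynthetic sense. The free phenols would not survive the enolate coupling and the oxidation that come earlier. No skeletal bond is simplified, but every earlier intermediate becomes non-acidic and non-oxidisable. The forward cleavage must be fast and free of base and strong protic acid, because C3–H enolises.

18 ⇒ 17. The C4=O π bond is exchanged for C4–H and O–H. An α-aryl ketone cannot be made as one enantiomer by a basic C–C coupling, whereas in the alcohol C3 is configurationally locked. The stereochemical problem becomes a reduction problem. The forward oxidation must be non-basic so that C3 is not touched.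

17 ⇒ 16. The C4–H bond is removed and both stereocentres are erased to a racemate. The ease of enolisation of C3 in 16, a liability elsewhere, is what a dynamic kinetic resolution needs. A racemic ketone therefore suffices. The forward step needs racemisation faster than hydride transfer, catalyst control of the C4 face, and hydride delivery anti to the C3 aryl group.

16 ⇒ 13 + 15. The C3–C1' bond is cut. It is the only bond joining the two halves, and cutting it leaves rings A and C as an intact chromanone. The target falls into two fragments of similar size. The forward step must monoarylate a base-sensitive enolate with an ortho-substituted aryl bromide and leave the vinyl group alone.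

15 ⇒ 14 and 13 ⇒ 12 ⇒ 11 ⇒ 10 ⇒ 9. The bonds cut are O–CH2 (in 15 and 13), C1'–Br (in 12), O2'–Si (re-added on going from 11 to 10) and O4'–CH3 (in 10). Bromine is introduced only when O2' is a free phenol, because then C1' is the single activated position; O4' is methylated while O2' is still silylated. Ring B is thereby reduced to 9, a tetrasubstituted arene with its two phenolic oxygens differentiated. The forward bromination must spare the vinyl group and the forward methylation must touch O4' only.

9 ⇒ 2 + 4. The C5'–C(quaternary) bond and the C4'–O bond are cut together. Adjacent carbon and oxygen substituents beside a methoxy group are the signature of nucleophile and electrophile added across an aryne. The crowded arene 9 is traced to a bromoarene and a five-carbon Grignard reagent, with two bonds made in one operation. The forward step must form one aryne only (through 5 and 6), add carbon at C5' and magnesium at C4' (7), transfer the allyl unit through its substituted end, and convert C–Mg into C–O (through 8).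

2 ⇒ 1 and 4 ⇒ 3. The O–Si bond and the C–Mg bond are cut. Both precursors are commercial. The forward steps are a silylation and a Grignard formation, the latter requiring suppression of Wurtz coupling.

## Other disconnections considered

Alternative 1: The cut removes O1–C8a, C4–C4a and O1–C2, so ring C is assembled between a ring A aryne and a ring B acrylic acid.
- Forward key step: fluoride would release the aryne from the ortho-silylaryl triflate A3. The carboxylate of the 2-aryl-3-methoxyacrylic acid A2 would add at the aryne carbon that becomes C8a, and the aryl anion at C4a would attack the acyl carbon. The four-membered intermediate would open to an ortho-acylphenoxide, which would close onto C2 with loss of the methoxy group to give the chloroisoflavone A1.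
- In its favour: three bonds and ring C form in one convergent operation, fluoride conditions leave the acetal groups and the vinyl group alone, and A1 has no stereocentre to lose.
- Against it here: A2 already contains the complete ring B with its 1,1-dimethylallyl group, and needs two further carbons (C3, C2) on C1'. The chlorine at C5 only orients the aryne and would have to be removed reductively beside the vinyl group. A3 is not commercial. C3 would still have to be made stereogenic by reduction and reoxidation.
- Structure: the alternative is the better plan for ring C (one step, three bonds). The chosen plan is the better one for ring B, where the substitution problem lies, and it takes ring C ready-made from 14.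
- Mechanism: both rely on a substituent beside an aryne to fix the orientation of addition. In the chosen plan that substituent (the C3' methoxy group) belongs to the target; in the alternative it is an auxiliary chlorine, and the acyl shift would have to outrun protonation of the aryl anion.
- Stereochemical endgame: equal in both plans, and the alternative is slightly better placed, since an isoflavone can be reduced at C2=C3 and C4=O in one pot.
- Step economy: the alternative is longer, by the syntheses of A2 and A3 and the dechlorination.

Alternative 2: The cut is C3–C4.
- Forward key step: in the sulfone A5 the ring A aldehyde (future C4) is tied through O1–C2 to the future C3, which bears a sulfonyl group and sits ortho to the free C2' phenol. Base would expel sulfinate to give the ortho-quinone methide A6. A chiral triazolylidene would convert the aldehyde into an acyl anion equivalent, whose addition to the exocyclic carbon of A6 would close the six-membered ring C, rearomatise ring B and give A4 with C3 set by the catalyst.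
- In its favour: ring C, the C3–C4 bond and the stereocentre would arise in one catalytic step at the ketone oxidation level, and O2' would emerge unprotected. On stereochemical economy this is better than the chosen plan, which needs a reduction and a reoxidation.
- Against it here: the new C3–H would be formed in a medium that must contain base (for sulfinate loss and carbene generation), so erosion of enantiomeric purity in the flask is the main threat. Benzoin-type self-reaction of the aldehyde and dimerisation of A6 would compete. A5 is far from commercial materials.
- Structure: the plans are complementary. The alternative presupposes the reverse-prenylated ring B that the chosen key step builds, and 11 would be its natural feed.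
- Mechanism: the alternative sets C3 kinetically while it is acidic. The chosen plan sets it as a non-enolisable alcohol and reveals the ketone only under base-free conditions, which is the more secure.
- Step economy: the endgame of the alternative is shorter by two steps (a point for it), but the assembly of A5 is estimated to cost more than that, so the overall count is comparable at lower certainty.

Alternative 3: The cut is C2–C3.
- Forward key step: the diazo ketone A8 would lose dinitrogen on Rh2(S-PTTL)4, and the carbene at C3 would insert into a C–H bond of the ortho-methoxy group of ring A, closing ring C and giving A7.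
- In its favour: O1–C2 comes from a cheap methoxy group, ring C and the stereocentre form together, and the conditions are neutral and base-free. For the labile C3–H this is better than the basic conditions that the chosen route has to pass through in its arylation step.
- Against it here: the insertion would have to form a six-membered ring into a primary C–H bond, while attack of the carbene on the O1 lone pair (a five-membered oxonium ylide, then a 1,2-methyl shift) is the easier path. The stereocentre is created at the carbene carbon, where catalyst control is least predictable. Ring B again has to be made first.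
- Structure: complementary to the chosen key step and equal to it in dependence on ring B.
- Mechanism: the chosen plan uses reaction types with an established record for each bond. The insertion would be working against the usual ring-size preference.
- Step economy: the alternative could be two steps shorter after the coupling of the two rings (equal or better on count), but the synthesis of A8 (C3–C4 bond formation, then diazo transfer) offsets part of this, and the risk is concentrated in one step.

Key step: step 3

Assumption: ring B is numbered C1' (bonded to C3) to C6'. The structures and the atom mapping of the key step were rechecked and needed no correction. The usual sense of induction of RuCl[(R,R)-TsDPEN](p-cymene) with aryl ketones ((R)-carbinol when the aryl group outranks the alkyl group) is taken to hold for 16.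

## Route

Step 1
Reactants: 1 4-bromo-2-methoxyphenol
Product: 2 (4-bromo-2-methoxyphenoxy)triisopropylsilane
Conditions: TIPSCl, imidazole, DMF, rt
Reagents that add atoms: triisopropylsilyl chloride, CC(C)[Si](Cl)(C(C)C)C(C)C
Why: Silylation of a phenol with a silyl chloride and imidazole; the triisopropylsilyl group is kept because it survives lithium amides and Grignard reagents, shields C1'–H from the base and does not migrate from oxygen to carbon.

Step 2
Reactants: 3 prenyl chloride (1-chloro-3-methylbut-2-ene)
Product: 4 prenylmagnesium chloride
Conditions: Mg turnings (excess), I2 (cat.), THF, 0 °C, slow addition; titrated and used at once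
Reagents that add atoms: magnesium, [Mg]
Why: Grignard formation by insertion of magnesium into the allylic C–Cl bond; low temperature, dilution and excess metal hold back Wurtz coupling.

Step 3
Reactants: 2 (4-bromo-2-methoxyphenoxy)triisopropylsilane; 4 prenylmagnesium chloride
Product: 9 2-methoxy-6-(2-methylbut-3-en-2-yl)-3-(triisopropylsilyloxy)phenol, via aryllithium 5 (not isolated), via aryne 6 (not isolated), via arylmagnesium chloride 7 (not isolated), via dimethyl arylboronate 8 (not isolated)
Conditions: 4 (3 equiv), THF, −78 °C; lithium 2,2,6,6-tetramethylpiperidide (1.5 equiv) added slowly, −78 → −20 °C; B(OMe)3, −78 °C → rt; 30% H2O2, aq NaOH, 0 °C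
Reagents that add atoms: hydrogen peroxide, OO (the C4' oxygen of 9); trimethyl borate, COB(OC)OC (the boron group of 8 only); lithium 2,2,6,6-tetramethylpiperidide, [Li]N1C(C)(C)CCCC1(C)C (the lithium of 5 only)
Why: The lithium amide removes the most acidic ring proton of 2, the one flanked by OMe and Br, to give 5, which loses LiBr on warming to the C4'–C5' aryne 6; the bulky silyl ether keeps the base away from C1'–H. The methoxy group at C3' polarises the aryne so that the carbon nucleophile enters at the remote carbon C5' and the carbon–magnesium bond forms at C4', where it is stabilised inductively and by chelation to OMe; C6' carries only hydrogen and adds no counter-bias. The allylic Grignard reagent 4 is expected to react through a six-membered, ene-like transition state in which magnesium passes to C4' while the dimethyl-substituted terminus bonds to C5', creating the quaternary 1,1-dimethylallyl group and the arylmagnesium 7 in one event. Trimethyl borate then converts 7 into the boronate 8, and alkaline hydrogen peroxide oxidises the C–B bond in place to the C4' phenol 9. The closest known reaction type is the three-component aryne coupling, that is carbomagnesiation of an aryne made from a haloarene followed by electrophilic trapping of the new aryl Grignard reagent; what is extrapolated is the allylic transposition of the prenyl unit, which is standard with carbonyl electrophiles. No ring is closed and no stereocentre is formed. Three selectivities are needed: the site of deprotonation (secured by the combined acidifying effect of OMe and Br), the orientation of addition to the aryne (secured by the C3' methoxy group) and attack through the substituted end of the prenyl unit (secured by the cyclic transition state and the low steric demand of an aryne carbon). The terminal alkene and the silyl ether should survive brief cold alkaline peroxide.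

Step 4
Reactants: 9 2-methoxy-6-(2-methylbut-3-en-2-yl)-3-(triisopropylsilyloxy)phenol
Product: 10 [2,3-dimethoxy-4-(2-methylbut-3-en-2-yl)phenoxy]triisopropylsilane
Conditions: MeI, K2CO3, acetone, reflux
Reagents that add atoms: iodomethane, CI
Why: Williamson O-methylation of the hindered phenoxide; dry carbonate in acetone does not cleave the aryl silyl ether, and because O2' stays masked only O4' is methylated.

Step 5
Reactants: 10 [2,3-dimethoxy-4-(2-methylbut-3-en-2-yl)phenoxy]triisopropylsilane
Product: 11 2,3-dimethoxy-4-(2-methylbut-3-en-2-yl)phenol
Conditions: Bu4NF, THF, 0 °C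
Reagents that add atoms: none
Why: Fluoride-induced cleavage of the aryl silyl ether, driven by the Si–F bond; nothing else in 10 reacts with fluoride.

Step 6
Reactants: 11 2,3-dimethoxy-4-(2-methylbut-3-en-2-yl)phenol
Product: 12 6-bromo-2,3-dimethoxy-4-(2-methylbut-3-en-2-yl)phenol
Conditions: NBS, iPr2NH (10 mol %), CH2Cl2, −20 → 0 °C
Reagents that add atoms: N-bromosuccinimide, O=C1CCC(=O)N1Br
Why: Electrophilic aromatic bromination directed by the free phenol: the para position (C5') is occupied and the other ortho position (C3') carries OMe, so C1' is the only activated site; the amine-catalysed reagent at low temperature delivers bromine ortho to OH and avoids free Br2, which would attack the vinyl group.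

Step 7
Reactants: 12 6-bromo-2,3-dimethoxy-4-(2-methylbut-3-en-2-yl)phenol
Product: 13 1-bromo-3,4-dimethoxy-2-(methoxymethoxy)-5-(2-methylbut-3-en-2-yl)benzene
Conditions: MOMCl, iPr2NEt, CH2Cl2, 0 °C → rt
Reagents that add atoms: chloromethyl methyl ether, COCCl
Why: O-alkylation of the phenol with an α-chloro ether and a hindered amine base; the acetal tolerates the basic coupling, the formate reduction and the periodinane oxidation that follow.

Step 8
Reactants: 14 7-hydroxychroman-4-one
Product: 15 7-(methoxymethoxy)chroman-4-one
Conditions: MOMCl, iPr2NEt, CH2Cl2, 0 °C → rt
Reagents that add atoms: chloromethyl methyl ether, COCCl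
Why: Same acetal protection as in step 7; masking the 7-OH keeps the ketone enolisable, since a 7-phenoxide would deactivate it as a vinylogous carboxylate.

Step 9
Reactants: 13 1-bromo-3,4-dimethoxy-2-(methoxymethoxy)-5-(2-methylbut-3-en-2-yl)benzene; 15 7-(methoxymethoxy)chroman-4-one
Product: 16 rac-3-[3,4-dimethoxy-2-(methoxymethoxy)-5-(2-methylbut-3-en-2-yl)phenyl]-7-(methoxymethoxy)chroman-4-one
Conditions: Pd(OAc)2 (5 mol %), 2-dicyclohexylphosphino-2',4',6'-triisopropylbiphenyl (10 mol %), K3PO4, toluene, 90 °C
Reagents that add atoms: none
Why: Palladium-catalysed α-arylation of a ketone enolate (Buchwald–Hartwig type): zerovalent palladium inserts into the C1'–Br bond, the potassium enolate of 15 replaces bromide on the metal and reductive elimination forms C3–C1'. The weak base K3PO4 keeps the enolate concentration low, which limits β-elimination of the ring C phenoxide, and the ortho-substituted aryl group on a now tertiary C3 should stop a second arylation; the racemic product is intended.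

Step 10
Reactants: 16 rac-3-[3,4-dimethoxy-2-(methoxymethoxy)-5-(2-methylbut-3-en-2-yl)phenyl]-7-(methoxymethoxy)chroman-4-one
Product: 17 (3R,4R)-3-[3,4-dimethoxy-2-(methoxymethoxy)-5-(2-methylbut-3-en-2-yl)phenyl]-7-(methoxymethoxy)chroman-4-ol (aryl and OH cis)
Conditions: RuCl[(R,R)-TsDPEN](p-cymene) (2 mol %), HCO2H/Et3N (5:2), EtOAc, 40 °C
Reagents that add atoms: none
Why: Noyori-type asymmetric transfer hydrogenation with dynamic kinetic resolution, a known combination for 3-arylchroman-4-ones: triethylammonium formate racemises C3 through the enol faster than hydride is transferred. The (R,R)-catalyst delivers hydride to the C4 face that gives the (4R)-carbinol and does so anti to the C3 aryl group, so only the (3R)-ketone is consumed and the cis-(3R,4R) alcohol should result; the ruthenium hydride does not reduce the isolated vinyl group.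

Step 11
Reactants: 17 (3R,4R)-3-[3,4-dimethoxy-2-(methoxymethoxy)-5-(2-methylbut-3-en-2-yl)phenyl]-7-(methoxymethoxy)chroman-4-ol
Product: 18 (3R)-3-[3,4-dimethoxy-2-(methoxymethoxy)-5-(2-methylbut-3-en-2-yl)phenyl]-7-(methoxymethoxy)chroman-4-one
Conditions: Dess–Martin periodinane, CH2Cl2, 0 °C → rt
Reagents that add atoms: none
Why: Dess–Martin oxidation of the secondary benzylic alcohol by ligand exchange at pentavalent iodine and internal proton removal; the medium is weakly acidic and base-free, so the C3 configuration set in step 10 should pass into the ketone without enolisation.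

Step 12
Reactants: 18 (3R)-3-[3,4-dimethoxy-2-(methoxymethoxy)-5-(2-methylbut-3-en-2-yl)phenyl]-7-(methoxymethoxy)chroman-4-one
Product: 19 pervilleanone, (3R)-7-hydroxy-3-[2-hydroxy-3,4-dimethoxy-5-(2-methylbut-3-en-2-yl)phenyl]chroman-4-one
Conditions: ZnBr2, n-PrSH, CH2Cl2, 0 °C, 10–15 min
Reagents that add atoms: none
Why: Lewis-acid-assisted acetal cleavage: ZnBr2 activates each methoxymethyl ether and the thiol captures the methoxymethyl cation as an O,S-acetal. The reaction should be over in minutes at 0 °C without protic acid or base, which keeps enolisation of C3 and cyclodehydration of the 2'-OH/C4=O pair to a minimum; the methyl ethers and the vinyl group are untouched.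

## Compound list

1 | 4-bromo-2-methoxyphenol | COc1cc(Br)ccc1O | starting material
2 | (4-bromo-2-methoxyphenoxy)triisopropylsilane | COc1cc(Br)ccc1O[Si](C(C)C)(C(C)C)C(C)C | intermediate
3 | prenyl chloride (1-chloro-3-methylbut-2-ene) | CC(C)=CCCl | starting material
4 | prenylmagnesium chloride | CC(C)=CC[Mg]Cl | intermediate
5 | [6-bromo-2-methoxy-3-(triisopropylsilyloxy)phenyl]lithium | COc1c([Li])c(Br)ccc1O[Si](C(C)C)(C(C)C)C(C)C | intermediate
6 | 3-methoxy-4-(triisopropylsilyloxy)benzyne | COC1=C(O[Si](C(C)C)(C(C)C)C(C)C)C=CC#C1 | intermediate
7 | [2-methoxy-6-(2-methylbut-3-en-2-yl)-3-(triisopropylsilyloxy)phenyl]magnesium chloride | C=CC(C)(C)c1ccc(O[Si](C(C)C)(C(C)C)C(C)C)c(OC)c1[Mg]Cl | intermediate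
8 | dimethyl [2-methoxy-6-(2-methylbut-3-en-2-yl)-3-(triisopropylsilyloxy)phenyl]boronate | C=CC(C)(C)c1ccc(O[Si](C(C)C)(C(C)C)C(C)C)c(OC)c1B(OC)OC | intermediate
9 | 2-methoxy-6-(2-methylbut-3-en-2-yl)-3-(triisopropylsilyloxy)phenol | C=CC(C)(C)c1ccc(O[Si](C(C)C)(C(C)C)C(C)C)c(OC)c1O | intermediate
10 | [2,3-dimethoxy-4-(2-methylbut-3-en-2-yl)phenoxy]triisopropylsilane | C=CC(C)(C)c1ccc(O[Si](C(C)C)(C(C)C)C(C)C)c(OC)c1OC | intermediate
11 | 2,3-dimethoxy-4-(2-methylbut-3-en-2-yl)phenol | C=CC(C)(C)c1ccc(O)c(OC)c1OC | intermediate
12 | 6-bromo-2,3-dimethoxy-4-(2-methylbut-3-en-2-yl)phenol | C=CC(C)(C)c1cc(Br)c(O)c(OC)c1OC | intermediate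
13 | 1-bromo-3,4-dimethoxy-2-(methoxymethoxy)-5-(2-methylbut-3-en-2-yl)benzene | C=CC(C)(C)c1cc(Br)c(OCOC)c(OC)c1OC | intermediate
14 | 7-hydroxychroman-4-one | O=C1CCOc2cc(O)ccc12 | starting material
15 | 7-(methoxymethoxy)chroman-4-one | COCOc1ccc2c(c1)OCCC2=O | intermediate
16 | rac-3-[3,4-dimethoxy-2-(methoxymethoxy)-5-(2-methylbut-3-en-2-yl)phenyl]-7-(methoxymethoxy)chroman-4-one | C=CC(C)(C)c1cc(C2COc3cc(OCOC)ccc3C2=O)c(OCOC)c(OC)c1OC | intermediate
17 | (3R,4R)-3-[3,4-dimethoxy-2-(methoxymethoxy)-5-(2-methylbut-3-en-2-yl)phenyl]-7-(methoxymethoxy)chroman-4-ol | C=CC(C)(C)c1cc([C@@H]2COc3cc(OCOC)ccc3[C@@H]2O)c(OCOC)c(OC)c1OC | intermediate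
18 | (3R)-3-[3,4-dimethoxy-2-(methoxymethoxy)-5-(2-methylbut-3-en-2-yl)phenyl]-7-(methoxymethoxy)chroman-4-one | C=CC(C)(C)c1cc([C@@H]2COc3cc(OCOC)ccc3C2=O)c(OCOC)c(OC)c1OC | intermediate
19 | pervilleanone, (3R)-7-hydroxy-3-[2-hydroxy-3,4-dimethoxy-5-(2-methylbut-3-en-2-yl)phenyl]chroman-4-one | C=CC(C)(C)c1cc([C@@H]2COc3cc(O)ccc3C2=O)c(O)c(OC)c1OC | target

## Step count and least certain steps

Total step count: 12. Longest linear sequence: 10 steps (steps 1, 3, 4, 5, 6, 7, 9, 10, 11, 12, from compound 1); steps 2 and 8 are one-step side branches.

**Step 3 (key step).** Most likely to go wrong: loss of regiocontrol in the allyl transfer (bonding through the unsubstituted end, which would give the linear prenyl isomer), because the transposition has its record with carbonyl electrophiles and not with arynes. Further risks are competing deprotonation at C6'–H, which would open an unbiased C5'–C6' aryne, and capture of the aryne by the amide base.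
Fallback: it sets out from 1 and comes back at 12, with the phenol oxygen of 1 now serving as O4' and its bromine as the C1' bromine.
- O-Prenylation of 1 (prenyl bromide, K2CO3, acetone) should give 4-bromo-2-methoxy-1-(3-methylbut-2-enyloxy)benzene F1.
- Aromatic Claisen rearrangement (N,N-diethylaniline, about 190 °C) moves the allyl unit with inversion to the only free ortho position, the para position being blocked by bromine, to give 4-bromo-2-methoxy-6-(2-methylbut-3-en-2-yl)phenol F2.
- Methylation (MeI, K2CO3) gives 5-bromo-1,2-dimethoxy-3-(2-methylbut-3-en-2-yl)benzene F3.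
- Lithiation between Br and OMe with lithium 2,2,6,6-tetramethylpiperidide in the presence of B(OiPr)3 at −78 °C (borate trapping in the flask, before LiBr can be lost), then H2O2, gives 12.

**Step 9.** Most likely to go wrong: ring opening of the chromanone enolate by β-elimination with decomposition, slow coupling at the ortho-substituted bromide, or Heck-type consumption of the vinyl group, because all three compete with the enolate capture on palladium.
Fallback: it sets out from 13 and comes back at 17.
- Bromine–lithium exchange on 13 (n-BuLi, THF, −78 °C) and quenching with 2-isopropoxy-4,4,5,5-tetramethyl-1,3,2-dioxaborolane should give the aryl pinacol boronate F4.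
- The partner starts from commercial 2',4'-dihydroxyacetophenone F5. MOMCl/K2CO3 protects the non-chelated 4'-OH to give 2'-hydroxy-4'-(methoxymethoxy)acetophenone F6.
- N,N-Dimethylformamide dimethyl acetal converts F6 into the enaminone F7, and I2 cyclises and iodinates this to 3-iodo-7-(methoxymethoxy)chromen-4-one F8.
- Suzuki coupling of F4 with F8 (Pd(PPh3)4, K2CO3, dioxane/H2O, 80 °C) gives the bis-acetal isoflavone F9.
- Transfer hydrogenation with RuCl[(R,R)-TsDPEN](p-cymene) and HCO2H/Et3N reduces first C2=C3 and then, with dynamic kinetic resolution of the ketone 16 formed in the flask, C4=O, to return at 17.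

**Step 12.** Most likely to go wrong: erosion of the C3 configuration by Lewis-acid-assisted enolisation during acetal cleavage, or cyclodehydration between the liberated 2'-OH and C4=O, because the product combines an acidic C3–H with a phenol placed over the ketone.
Fallback: it sets out from 12 and 14 and comes back at 19, replacing acid-labile by fluoride-labile protection.
- 12 is silylated (TBSCl, imidazole, DMF) to tert-butyl[6-bromo-2,3-dimethoxy-4-(2-methylbut-3-en-2-yl)phenoxy]dimethylsilane F10.
- 14 is silylated (TIPSCl, imidazole, DMF) to 7-(triisopropylsilyloxy)chroman-4-one F11.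
- The arylation conditions of step 9 (dry K3PO4 in toluene does not cleave aryl silyl ethers) give the racemic bis-silyl isoflavanone F12.
- The conditions of step 10 give the cis-(3R,4R) alcohol F13, and Dess–Martin oxidation gives the (R)-ketone F14.
- Both silyl ethers are removed with Bu4NF buffered with AcOH in THF at 0 °C to give 19.

**Step 10.** Most likely to go wrong: incomplete stereocontrol, either because racemisation of the hindered ketone does not keep pace with reduction or because the bulky ortho-substituted aryl group weakens the facial preference of the catalyst.
Fallback: it sets out from 16 and comes back at 18. Preparative HPLC of 16 on a chiral stationary phase separates the enantiomers; the (R)-enantiomer is 18, and the other is racemised with Et3N and recycled. No new compound is made.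

**Step 6.** Most likely to go wrong: ipso attack of the electrophile at C5' with loss of the tertiary allylic group, or bromine addition to the vinyl group, because the para position of the phenol is electron-rich and bears a group that can leave as a stabilised cation.
Fallback: it sets out from 11 and comes back at 13.
- 11 is protected (MOMCl, iPr2NEt) as 2,3-dimethoxy-1-(methoxymethoxy)-4-(2-methylbut-3-en-2-yl)benzene F15.
- Directed ortho-lithiation (n-BuLi, THF, 0 °C; C1'–H is the only hydrogen ortho to a directing group) and quenching with 1,2-dibromotetrachloroethane gives 13.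

## Further compounds

F1 | step 3 | 4-bromo-2-methoxy-1-(3-methylbut-2-enyloxy)benzene | COc1cc(Br)ccc1OCC=C(C)C
F2 | step 3 | 4-bromo-2-methoxy-6-(2-methylbut-3-en-2-yl)phenol | C=CC(C)(C)c1cc(Br)cc(OC)c1O
F3 | step 3 | 5-bromo-1,2-dimethoxy-3-(2-methylbut-3-en-2-yl)benzene | C=CC(C)(C)c1cc(Br)cc(OC)c1OC
F4 | step 9 | 2-[3,4-dimethoxy-2-(methoxymethoxy)-5-(2-methylbut-3-en-2-yl)phenyl]-4,4,5,5-tetramethyl-1,3,2-dioxaborolane | C=CC(C)(C)c1cc(B2OC(C)(C)C(C)(C)O2)c(OCOC)c(OC)c1OC
F5 | step 9 | 2',4'-dihydroxyacetophenone (commercial) | CC(=O)c1ccc(O)cc1O
F6 | step 9 | 2'-hydroxy-4'-(methoxymethoxy)acetophenone | CC(=O)c1ccc(OCOC)cc1O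
F7 | step 9 | (E)-3-(dimethylamino)-1-[2-hydroxy-4-(methoxymethoxy)phenyl]prop-2-en-1-one | CN(C)/C=C/C(=O)c1ccc(OCOC)cc1O
F8 | step 9 | 3-iodo-7-(methoxymethoxy)chromen-4-one | COCOc1ccc2c(c1)occ(I)c2=O
F9 | step 9 | 3-[3,4-dimethoxy-2-(methoxymethoxy)-5-(2-methylbut-3-en-2-yl)phenyl]-7-(methoxymethoxy)chromen-4-one | C=CC(C)(C)c1cc(-c2coc3cc(OCOC)ccc3c2=O)c(OCOC)c(OC)c1OC
F10 | step 12 | tert-butyl[6-bromo-2,3-dimethoxy-4-(2-methylbut-3-en-2-yl)phenoxy]dimethylsilane | C=CC(C)(C)c1cc(Br)c(O[Si](C)(C)C(C)(C)C)c(OC)c1OC
F11 | step 12 | 7-(triisopropylsilyloxy)chroman-4-one | CC(C)[Si](Oc1ccc2c(c1)OCCC2=O)(C(C)C)C(C)C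
F12 | step 12 | rac-3-[2-(tert-butyldimethylsilyloxy)-3,4-dimethoxy-5-(2-methylbut-3-en-2-yl)phenyl]-7-(triisopropylsilyloxy)chroman-4-one | C=CC(C)(C)c1cc(C2COc3cc(O[Si](C(C)C)(C(C)C)C(C)C)ccc3C2=O)c(O[Si](C)(C)C(C)(C)C)c(OC)c1OC
F13 | step 12 | (3R,4R)-3-[2-(tert-butyldimethylsilyloxy)-3,4-dimethoxy-5-(2-methylbut-3-en-2-yl)phenyl]-7-(triisopropylsilyloxy)chroman-4-ol | C=CC(C)(C)c1cc([C@@H]2COc3cc(O[Si](C(C)C)(C(C)C)C(C)C)ccc3[C@@H]2O)c(O[Si](C)(C)C(C)(C)C)c(OC)c1OC
F14 | step 12 | (3R)-3-[2-(tert-butyldimethylsilyloxy)-3,4-dimethoxy-5-(2-methylbut-3-en-2-yl)phenyl]-7-(triisopropylsilyloxy)chroman-4-one | C=CC(C)(C)c1cc([C@@H]2COc3cc(O[Si](C(C)C)(C(C)C)C(C)C)ccc3C2=O)c(O[Si](C)(C)C(C)(C)C)c(OC)c1OC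
F0 | step 10 | none | none
F15 | step 6 | 2,3-dimethoxy-1-(methoxymethoxy)-4-(2-methylbut-3-en-2-yl)benzene | C=CC(C)(C)c1ccc(OCOC)c(OC)c1OC
A1 | alternative 1 | 5-chloro-7,2'-bis(methoxymethoxy)-3',4'-dimethoxy-5'-(2-methylbut-3-en-2-yl)isoflavone | C=CC(C)(C)c1cc(-c2coc3cc(OCOC)cc(Cl)c3c2=O)c(OCOC)c(OC)c1OC
A2 | alternative 1 | 2-[3,4-dimethoxy-2-(methoxymethoxy)-5-(2-methylbut-3-en-2-yl)phenyl]-3-methoxyprop-2-enoic acid | C=CC(C)(C)c1cc(C(=COC)C(=O)O)c(OCOC)c(OC)c1OC
A3 | alternative 1 | 3-chloro-5-(methoxymethoxy)-2-(trimethylsilyl)phenyl trifluoromethanesulfonate | COCOc1cc(Cl)c([Si](C)(C)C)c(OS(=O)(=O)C(F)(F)F)c1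
A4 | alternative 2 | (R)-7-O-(tert-butyldimethylsilyl)pervilleanone | C=CC(C)(C)c1cc([C@@H]2COc3cc(O[Si](C)(C)C(C)(C)C)ccc3C2=O)c(O)c(OC)c1OC
A5 | alternative 2 | 4-(tert-butyldimethylsilyloxy)-2-{2-[2-hydroxy-3,4-dimethoxy-5-(2-methylbut-3-en-2-yl)phenyl]-2-(4-methylphenylsulfonyl)ethoxy}benzaldehyde | C=CC(C)(C)c1cc(C(COc2cc(O[Si](C)(C)C(C)(C)C)ccc2C=O)S(=O)(=O)c2ccc(C)cc2)c(O)c(OC)c1OC
A6 | alternative 2 | ortho-quinone methide of ring B, 4-(tert-butyldimethylsilyloxy)-2-{2-[4,5-dimethoxy-3-(2-methylbut-3-en-2-yl)-6-oxocyclohexa-2,4-dien-1-ylidene]ethoxy}benzaldehyde | C=CC(C)(C)C1=CC(=CCOc2cc(O[Si](C)(C)C(C)(C)C)ccc2C=O)C(=O)C(OC)=C1OC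
A7 | alternative 3 | (R)-7,2'-bis-O-(triisopropylsilyl)pervilleanone | C=CC(C)(C)c1cc([C@@H]2COc3cc(O[Si](C(C)C)(C(C)C)C(C)C)ccc3C2=O)c(O[Si](C(C)C)(C(C)C)C(C)C)c(OC)c1OC
A8 | alternative 3 | 2-diazo-2-[3,4-dimethoxy-5-(2-methylbut-3-en-2-yl)-2-(triisopropylsilyloxy)phenyl]-1-[2-methoxy-4-(triisopropylsilyloxy)phenyl]ethanone | C=CC(C)(C)c1cc(C(=[N+]=[N-])C(=O)c2ccc(O[Si](C(C)C)(C(C)C)C(C)C)cc2OC)c(O[Si](C(C)C)(C(C)C)C(C)C)c(OC)c1OC
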